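**Retrosynthetic overview**

1. Sceptrin ⇒ two cyanamide annulations (both 2-aminoimidazoles made last) ⇒ bis(α-aminoketone) ⇒ bis(chloromethyl ketone) ⇒ C2-symmetric all-trans 3,4-diacetylcyclobutane already carrying both bromopyrrole amides.
2. Key disconnection: cyclobutane ⇒ two molecules of an (E)-γ-amido enone, head to head. The Cβ–Cβ bond joins two enone β-carbons (both electrophilic) after one-electron reduction of one enone to a β-nucleophilic radical anion (homoenolate-type synthon) on a chiral Lewis acid. Cα–Cα closure follows in the same step, so all four stereocentres are set there.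
3. Enone ⇒ cross-metathesis of N-allyl-4-bromopyrrole-2-carboxamide with methyl vinyl ketone; amide ⇒ allylamine + 4-bromo-2-(trichloroacetyl)pyrrole.
4. Ring order: pyrroles are bought; cyclobutane (step 3); both imidazoles (step 6).

Assumption: the sense of induction of the chiral Lewis acid in step 3 must be fixed by experiment; the ligand enantiomer that exposes the Cβ Re face (giving the 1R,2R,3S,4S cycloadduct) is used, and its mirror image would give the antipode.
Assumption: only closed-shell species that persist in the flask are numbered as non-isolated intermediates (radical ions are described in the Why lines). Carbon-containing building blocks are numbered as starting materials. Cyanamide is both such a building block and the reagent of step 6, where two molecules are taken up (one per imidazole ring), so it stands on both lines of that step.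

**Route**

Step 1
Reactants: 1 2,2,2-trichloro-1-(4-bromo-1H-pyrrol-2-yl)ethan-1-one; 2 allylamine
Product: 3 N-allyl-4-bromo-1H-pyrrole-2-carboxamide
Conditions: allylamine (1.2 equiv), MeCN, 23 °C
Reagents that add atoms: none
Why: Haloform-type acyl substitution, in which the trichloromethyl ketone acts as an activated acyl donor and the amine expels CCl3 (as CHCl3), so the pyrrole N–H needs no protection; no stereocentre is formed.

Step 2
Reactants: 3 N-allyl-4-bromo-1H-pyrrole-2-carboxamide; 4 methyl vinyl ketone (3 equiv)
Product: 5 (E)-4-bromo-N-(4-oxopent-2-en-1-yl)-1H-pyrrole-2-carboxamide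
Conditions: second-generation Hoveyda–Grubbs catalyst RuCl2(H2IMes)(=CH-C6H4-2-O-i-Pr) (2.5 mol%), CH2Cl2, 40 °C
Reagents that add atoms: none
Why: Olefin cross-metathesis between a reactive terminal allyl amide and an electron-poor vinyl ketone that does not homodimerise gives the cross product selectively, with the E-alkene (>20:1) under thermodynamic control.

Step 3
Reactants: 5 (E)-4-bromo-N-(4-oxopent-2-en-1-yl)-1H-pyrrole-2-carboxamide (two molecules)
Product: 6 N,N'-{[(1R,2R,3S,4S)-3,4-diacetylcyclobutane-1,2-diyl]bis(methylene)}bis(4-bromo-1H-pyrrole-2-carboxamide)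
Conditions: fac-Ir(ppy)3 (1 mol%), Gd(OTf)3 (10 mol%), (S,S)-i-Pr-pybox (20 mol%), MeCN (0.4 M, degassed), 450 nm LEDs, −20 °C
Reagents that add atoms: none
Why: Proposed new method: a radical-anion (reductive-umpolung) [2+2] homodimerisation. Photoexcited fac-Ir(ppy)3 (about −1.7 volts against SCE) transfers one electron to the enone held on the chiral trivalent-gadolinium Lewis acid; coordination is expected to bring the aliphatic enone, about −2.1 volts when free, within reach. The normally electrophilic β-carbon thereby becomes a nucleophilic β-radical/metal enolate (a homoenolate-type d3 synthon) that adds to the β-carbon of a second enone, forming the key Cβ–Cβ bond between two carbons that are both acceptors in the ground state. 4-Exo closure of the resulting α-keto radical onto the enolate carbon gives the cyclobutane ketyl, which returns its electron to tetravalent iridium or to the next bound enone (chain), so the process is redox-neutral and strictly head to head. The ligand shields one face so that both Cβ centres are attacked on their Re faces (like topicity, giving 1R,2R), and ring closure places each acetyl group trans to its neighbours (3S,4S; these two centres are epimerisable, so the all-trans isomer is also the thermodynamic sink). Closest known reaction type: the visible-light photocatalytic radical-anion [2+2] cycloaddition of aryl enones under dual chiral lanthanide Lewis acid/photoredox catalysis, extended here to an aliphatic enone by using a stronger excited-state reductant.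

Step 4
Reactants: 6 N,N'-{[(1R,2R,3S,4S)-3,4-diacetylcyclobutane-1,2-diyl]bis(methylene)}bis(4-bromo-1H-pyrrole-2-carboxamide)
Product: 7 N,N'-{[(1R,2R,3S,4S)-3,4-bis(chloroacetyl)cyclobutane-1,2-diyl]bis(methylene)}bis(4-bromo-1H-pyrrole-2-carboxamide)
Conditions: BnNMe3ICl2 (4.2 equiv), THF, 60 °C
Reagents that add atoms: benzyltrimethylammonium dichloroiodate, C[N+](C)(C)Cc1ccccc1.Cl[I-]Cl
Why: Electrophilic α-halogenation of a methyl ketone through its enol, where the mild dichloroiodate halogenates the unhindered CH3 side and is too weak to attack the acyl-deactivated bromopyrrole; the ring stereocentres stay in their all-trans thermodynamic arrangement.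

Step 5
Reactants: 7 N,N'-{[(1R,2R,3S,4S)-3,4-bis(chloroacetyl)cyclobutane-1,2-diyl]bis(methylene)}bis(4-bromo-1H-pyrrole-2-carboxamide)
Product: 9 N,N'-{[(1R,2R,3S,4S)-3,4-diglycylcyclobutane-1,2-diyl]bis(methylene)}bis(4-bromo-1H-pyrrole-2-carboxamide) dihydrochloride, via bis(diformylamide) 8 (not isolated)
Conditions: NaN(CHO)2 (2.5 equiv), MeCN, 35 °C; then HCl, MeOH, 23 °C
Reagents that add atoms: sodium diformylamide, [Na+].O=C[N-]C=O; hydrogen chloride, Cl
Why: Gabriel-type SN2 amination, in which the non-basic diformylamide anion displaces the primary α-chloride without over-alkylation and acid methanolysis releases the amine directly as its hydrochloride, which blocks self-condensation of the α-aminoketone; no stereocentre is touched.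

Step 6
Reactants: 9 N,N'-{[(1R,2R,3S,4S)-3,4-diglycylcyclobutane-1,2-diyl]bis(methylene)}bis(4-bromo-1H-pyrrole-2-carboxamide) dihydrochloride; 10 cyanamide (two molecules)
Product: 12 sceptrin, via bis(guanidinoacetyl) compound 11 (not isolated)
Conditions: H2NCN (10 equiv), H2O, pH 4.5, 95 °C; then NaHCO3 (aq), reversed-phase chromatography
Reagents that add atoms: cyanamide, NC#N
Why: Marckwald-type 2-aminoimidazole synthesis, in which each of the two ammonium groups adds to one molecule of cyanamide (two molecules in all) to give a guanidine that cyclodehydrates onto the neighbouring ketone; the two ketone-bearing ring carbons are already all-trans and become configurationally fixed imidazole-bearing carbons (S,S), with the CH2N-bearing carbons (R,R) untouched.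

**Compound list**

1 | 2,2,2-trichloro-1-(4-bromo-1H-pyrrol-2-yl)ethan-1-one | O=C(c1cc(Br)c[nH]1)C(Cl)(Cl)Cl | starting material
2 | allylamine | NCC=C | starting material
3 | N-allyl-4-bromo-1H-pyrrole-2-carboxamide | C=CCNC(=O)c1cc(Br)c[nH]1 | intermediate
4 | methyl vinyl ketone | CC(=O)C=C | starting material
5 | (E)-4-bromo-N-(4-oxopent-2-en-1-yl)-1H-pyrrole-2-carboxamide | CC(=O)/C=C/CNC(=O)c1cc(Br)c[nH]1 | intermediate
6 | N,N'-{[(1R,2R,3S,4S)-3,4-diacetylcyclobutane-1,2-diyl]bis(methylene)}bis(4-bromo-1H-pyrrole-2-carboxamide), all-trans | CC(=O)[C@H]1[C@H](CNC(=O)c2cc(Br)c[nH]2)[C@@H](CNC(=O)c2cc(Br)c[nH]2)[C@@H]1C(C)=O | intermediate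
7 | (1R,2R,3S,4S) all-trans bis(chloromethyl ketone) | ClCC(=O)[C@H]1[C@H](CNC(=O)c2cc(Br)c[nH]2)[C@@H](CNC(=O)c2cc(Br)c[nH]2)[C@@H]1C(=O)CCl | intermediate
8 | (1R,2R,3S,4S) all-trans bis(N,N-diformylaminomethyl ketone), not isolated | O=CN(C=O)CC(=O)[C@H]1[C@H](CNC(=O)c2cc(Br)c[nH]2)[C@@H](CNC(=O)c2cc(Br)c[nH]2)[C@@H]1C(=O)CN(C=O)C=O | intermediate
9 | (1R,2R,3S,4S) all-trans bis(aminomethyl ketone) dihydrochloride | NCC(=O)[C@H]1[C@H](CNC(=O)c2cc(Br)c[nH]2)[C@@H](CNC(=O)c2cc(Br)c[nH]2)[C@@H]1C(=O)CN.Cl.Cl | intermediate
10 | cyanamide | NC#N | starting material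
11 | (1R,2R,3S,4S) all-trans bis(guanidinomethyl ketone) dihydrochloride, not isolated | NC(=N)NCC(=O)[C@H]1[C@H](CNC(=O)c2cc(Br)c[nH]2)[C@@H](CNC(=O)c2cc(Br)c[nH]2)[C@@H]1C(=O)CNC(N)=N.Cl.Cl | intermediate
12 | sceptrin, N,N'-{[(1R,2R,3S,4S)-3,4-bis(2-amino-1H-imidazol-5-yl)cyclobutane-1,2-diyl]bis(methylene)}bis(4-bromo-1H-pyrrole-2-carboxamide) | Nc1ncc([C@H]2[C@H](CNC(=O)c3cc(Br)c[nH]3)[C@@H](CNC(=O)c3cc(Br)c[nH]3)[C@@H]2c2cnc(N)[nH]2)[nH]1 | target

**Totals**

Total step count: 6. Longest linear sequence: 6 steps (1 → 3 → 5 → 6 → 7 → 9 → 12).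

**Three steps most likely to fail**

Step 3 (key dimerisation). The risks are:
- The aliphatic enone may not be reduced, or its unstabilised ketyl may not close, giving hydrodimer instead of cyclobutane.
- One-point binding of the enone may give low ee. Crystallisation of C2-symmetric 6 can upgrade ee, and if both partners are catalyst-bound the wrong pairing is shed as a cis diastereomer.
- The amide oxygen may add to the Lewis-acid-activated enone (oxazoline formation).

The fallback sets out from 3 and comes back at 6, using a redox-auxiliary ketone that is reduced easily and binds a chiral Lewis acid at two points. 1-Methylimidazole is lithiated (n-BuLi, THF, −78 °C) and acylated with N-methoxy-N-methylacrylamide to give the vinyl ketone 1-(1-methyl-1H-imidazol-2-yl)prop-2-en-1-one F1. Cross-metathesis of 3 with F1 (same ruthenium catalyst as step 2) gives the 2-acylimidazole enone F2. Its radical-anion [2+2] homodimerisation, a substrate class known to undergo this photocatalysis, is run with Ru(bpy)3Cl2, i-Pr2NEt and Sc(OTf)3/(S,S)-t-Bu-pybox under visible light and gives the all-trans bis(2-acylimidazole) cycloadduct F3. Excess MeMgBr converts both ketones into the bis(tertiary carbinol) F4. N-Methylation with MeOTf followed by DBU expels the imidazolium unit from each carbinol and releases the two methyl ketones, which is compound 6.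

Step 4 (chlorination). The risks are halogenation of the pyrrole C5 position or of the ring methine instead of the methyl group. The fallback sets out from 6 and comes back at 7; it fixes the regiochemistry by C–C bond formation and brings in chloride as a nucleophile. Double Claisen formylation (HCO2Et, NaH, THF) can only give a stable enolate on the methyl side and affords the bis(β-keto aldehyde) F5. Deformylative diazo transfer (MsN3, Et3N, MeCN) gives the bis(diazomethyl ketone) F6. HCl in dioxane at 0 °C then gives 7 with loss of nitrogen.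

Step 6 (double annulation, together with the handling of the self-condensing aminoketone 9). The fallback sets out from 7 and comes back at 12, bypassing the free aminoketone. Condensation of the bis(chloromethyl ketone) with excess N-Boc-guanidine (NaI 0.2 equiv, DMF, 23 °C; α-haloketone–guanidine cyclocondensation) gives the bis(N-Boc-2-aminoimidazole) F7. The Boc group is drawn on the ring nitrogen next to C5; its exact position does not matter. TFA in CH2Cl2 followed by NaHCO3 removes both Boc groups and gives 12.

**Further compounds**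

F1 | step 3 | 1-(1-methyl-1H-imidazol-2-yl)prop-2-en-1-one | C=CC(=O)c1nccn1C
F2 | step 3 | (E)-4-bromo-N-[4-(1-methyl-1H-imidazol-2-yl)-4-oxobut-2-en-1-yl]-1H-pyrrole-2-carboxamide | Cn1ccnc1C(=O)/C=C/CNC(=O)c1cc(Br)c[nH]1
F3 | step 3 | N,N'-{[(1R,2R,3S,4S)-3,4-bis(1-methyl-1H-imidazole-2-carbonyl)cyclobutane-1,2-diyl]bis(methylene)}bis(4-bromo-1H-pyrrole-2-carboxamide) | Cn1ccnc1C(=O)[C@H]1[C@H](CNC(=O)c2cc(Br)c[nH]2)[C@@H](CNC(=O)c2cc(Br)c[nH]2)[C@@H]1C(=O)c1nccn1C
F4 | step 3 | N,N'-{[(1R,2R,3S,4S)-3,4-bis[1-hydroxy-1-(1-methyl-1H-imidazol-2-yl)ethyl]cyclobutane-1,2-diyl]bis(methylene)}bis(4-bromo-1H-pyrrole-2-carboxamide), carbinol centres as a mixture | CC(O)(c1nccn1C)[C@H]1[C@H](CNC(=O)c2cc(Br)c[nH]2)[C@@H](CNC(=O)c2cc(Br)c[nH]2)[C@@H]1C(C)(O)c1nccn1C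
F5 | step 4 | N,N'-{[(1R,2R,3S,4S)-3,4-bis(3-oxopropanoyl)cyclobutane-1,2-diyl]bis(methylene)}bis(4-bromo-1H-pyrrole-2-carboxamide), present as its hydroxymethylene tautomer | O=CCC(=O)[C@H]1[C@H](CNC(=O)c2cc(Br)c[nH]2)[C@@H](CNC(=O)c2cc(Br)c[nH]2)[C@@H]1C(=O)CC=O
F6 | step 4 | N,N'-{[(1R,2R,3S,4S)-3,4-bis(diazoacetyl)cyclobutane-1,2-diyl]bis(methylene)}bis(4-bromo-1H-pyrrole-2-carboxamide) | [N-]=[N+]=CC(=O)[C@H]1[C@H](CNC(=O)c2cc(Br)c[nH]2)[C@@H](CNC(=O)c2cc(Br)c[nH]2)[C@@H]1C(=O)C=[N+]=[N-]
F7 | step 6 | di-tert-butyl 4,4'-{(1S,2S,3R,4R)-3,4-bis[(4-bromo-1H-pyrrole-2-carboxamido)methyl]cyclobutane-1,2-diyl}bis(2-amino-1H-imidazole-1-carboxylate) | CC(C)(C)OC(=O)n1cc(nc1N)[C@H]1[C@H](CNC(=O)c2cc(Br)c[nH]2)[C@@H](CNC(=O)c2cc(Br)c[nH]2)[C@@H]1c1cn(C(=O)OC(C)(C)C)c(N)n1
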